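A small charge of free catalyst keeps little substrate on itself, but these flasks do not all have a small charge. Catalyst intermediate A, catalyst intermediate B and catalyst intermediate C each carry one substrate, and the resting dimer carries two on its two catalysts. The ratio c(free catalyst)/c(substrate), 74.1% in zeta, is the hold-up, the share of the substrate charged that the catalyst can keep bound.

common to all: substrate 0.81 M
- larch: reagent 0.81 M; free catalyst 28 mM; temperature 35 °C; run made earlier
- cedar: reagent 0.81 M; free catalyst 370 mM; temperature 46 °C; run made earlier
- theta: reagent 0.810 M; free catalyst 140 mM; temperature 40 °C; time 2.5 h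
- gamma: reagent 0.810 M; free catalyst 80 mM; temperature 40 °C; time 2.5 h
- epsilon: reagent 0.810 M; free catalyst 300 mM; temperature 40 °C; time 2.5 h
- eta: reagent 0.810 M; free catalyst 50 mM; temperature 40 °C; time 2.5 h
- zeta: reagent 0.810 M; free catalyst 600 mM; temperature 40 °C; time 2.5 h

- ranking by amount of target, in percent of the substrate charged, from high to low, at 2.5 h (theta / gamma / epsilon / eta / zeta)
- the same order at 20 h (theta / gamma / epsilon / eta / zeta)
- the amount of target, in percent of the substrate charged of the flask you put first, at 2.5 h
- the amount of target, in percent of the substrate charged of the flask you put last, at 2.5 h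

- percentages count the substrate that a species holds: one side product or resting dimer counts as two
- what was read earlier has a scatter of 1 percentage point, one standard deviation
- reactions considered so far: catalyst intermediate B <-> by-product + catalyst intermediate C; 2 catalyst intermediate A <-> resting dimer; substrate + free catalyst -> catalyst intermediate A; catalyst intermediate C <-> free catalyst + target; reagent + catalyst intermediate A -> catalyst intermediate B; substrate + target -> side product

cedar run (percent of the substrate charged)

| time / min | target / % |
|---|---|
| 6.00 | 0.6 |
| 12.0 | 0 |
| 20.0 | 4.7 |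
| 40.0 | 14.1 |
| 80.0 | 31.2 |

I read the cedar table downward. Target is 0% at 12.0 min, then 4.7% at 20.0 min, so I read a late start. The last two rows give a turnover frequency, per catalyst charged, of 0.562 /h at 46 °C, as a reading. Drawn back, their line reaches zero at 7.02 min.

larch run (percent of the substrate charged)

| time / min | target / % |
|---|---|
| 6.00 | 0.7 |
| 20.0 | 1.2 |
| 40.0 | 0 |
| 50.0 | 1.7 |
| 80.0 | 1.0 |

The larch run ends at 1.0% with a scatter of 1 percentage point, so I read no rate from it.

At 40 °C I assume 0.7 of the cedar rate, which is my own factor. That gives 0.937 turnovers by 2.5 h, and so 5.78% target in eta. The same line gives 69.4% in zeta. With a full hold-up on top, zeta's line asks for 143% of the substrate charged, more than the charge. So I expect zeta to leave the line, and its substrate kept on catalyst makes me doubt its lead at 20 h.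

The forecast differs from me there. It gives zeta > epsilon > theta > gamma > eta at 2.5 h, with 45% and 4%, and zeta > epsilon > theta > gamma > eta at 20 h, holding that “high loadings finish with less side-product loss”.

The flasks give zeta > epsilon > theta > gamma > eta at 2.5 h, with 41.3% in zeta and 5.51% in eta. At 20 h they give epsilon > zeta > theta > gamma > eta, with epsilon at 74.5% and zeta at 68.3%.

    catalyst intermediate B ⇌ by-product + catalyst intermediate C (K = 6.60 M, k = 0.640 /h, Ea = 103 kJ/mol, ΔH = −24.0 kJ/mol)
    2 catalyst intermediate A ⇌ resting dimer (K = 900 /M, k = 2.20 /M/h, Ea = 85.0 kJ/mol, ΔH = 0 kJ/mol)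
    substrate + free catalyst → catalyst intermediate A (k = 75.0 /M/h, Ea = 69.0 kJ/mol)
    catalyst intermediate C ⇌ free catalyst + target (K = 40.0 M, k = 18.0 /h, Ea = 93.0 kJ/mol, ΔH = −39.0 kJ/mol)
    reagent + catalyst intermediate A → catalyst intermediate B (k = 3.30 /M/h, Ea = 62.0 kJ/mol)
    substrate + target → side product (k = 0.150 /M/h, Ea = 79.0 kJ/mol)
    (constants at 40 °C)

In zeta at 2.5 h, substrate stands at 0.0156%, while catalyst intermediate A, catalyst intermediate B, catalyst intermediate C and the resting dimer, an off-cycle resting state, together hold 78.5% of the catalyst. By the hold-up that is 58.2% of the substrate charged, which leaves 41.8%, and zeta shows 41.3% target and 0.551% side product. In epsilon at 25.0 h, the resting dimer's 45.1% of the catalyst is 16.7% of the substrate charged, which leaves 83.3%, of which side product holds 8.13% and target 74.7%.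

The runs come from a simulation from invented constants.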